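The data come from a simulation on assumed constants; noise was put on by code.

In the oak and elm runs the open intermediate reads highest at 0.833 h, and one ratio carries that top to a new flask.

| flask | starting material | partner | protic impurity | remark | time |
|---|---|---|---|---|---|
| oak | 1.3 M | 0.65 M | 0.65 M | run made earlier |  |
| elm | 1.3 M | 0.98 M | 0.65 M | run made earlier |  |
| birch | 2.6 M | 1.3 M | 0.65 M | run made earlier |  |
| flask | 1.3 M | 1.30 M | 0.650 M |  | 10 h |

| run | time / h | open intermediate / % | target / % | starting material / % |
|---|---|---|---|---|
| oak | 0.250 | 6.8 | 0.8 | 80.7 |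
| oak | 0.417 | 8.9 | 0 | 70.4 |
| oak | 0.833 | 13.4 | 1.0 | 52.4 |
| oak | 1.50 | 12.2 | 0.7 | 35.8 |
| oak | 3.00 | 5.2 | 2.2 | 18.9 |
| oak | 6.00 | 2.2 | 5.5 | 7.4 |
| oak | 12.0 | 0.7 | 5.4 | 3.4 |
| elm | 0.250 | 6.3 | 0.9 | 81.7 |
| elm | 0.417 | 10.4 | 0.4 | 71.5 |
| elm | 0.833 | 13.8 | 1.5 | 50.7 |
| elm | 1.50 | 11.7 | 2.5 | 36.1 |
| elm | 3.00 | 5.4 | 2.9 | 18.5 |
| elm | 6.00 | 3.0 | 6.2 | 6.7 |
| elm | 12.0 | 0.8 | 7.2 | 3.6 |
| birch | 0.250 | 8.1 | 0.1 | 80.8 |
| birch | 0.667 | 12.0 | 0 | 59.9 |
| birch | 1.50 | 10.3 | 3.0 | 40.8 |
| birch | 4.00 | 4.6 | 4.9 | 17.5 |
| birch | 12.0 | 1.3 | 8.8 | 5.1 |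

(readings scatter by 1 percentage point)

- time up to 10 h at which open intermediate stands highest
- the amount of open intermediate, in percent of the starting material charged, at that time



At the top, making and loss of the open intermediate balance, so [open intermediate]/[starting material] there equals making constant over loss constant, a quasi-steady-state ratio. Oak and elm together read 0.264 at a mean [partner] of 0.815 M, and birch, past its top, still reads 0.263 at 4.00 h. With the mean starting material of oak and elm at that top, the first round gives 13.6%.

But the flask holds 1.30 M of partner, which is more, so that link needs reforging. In oak and elm, starting material falls at 0.795 h⁻¹, and the first readings show open intermediate made at 0.289 h⁻¹, an early ratio of 36.4% between two rates read there, not a measured share of the whole run. Target in those runs at 12.0 h averages 6.30%; with that early ratio taken as a rough stand-in for the passage through open intermediate, target's part of the loss comes to about 17.3%. Scaled with [partner], this raises the loss constant by 10.3%. The second round thus gives the flask ratio 0.239, and 12.3% near 0.833 h.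

The forecast says 13.2% at 0.85 h: “The flask matches oak and elm in starting material and impurity, with more partner”. That stands 0.90 percentage points above this reckoning.

The flask gives 12.5% at 0.918 h, within the forecast's margin, so reading the top of oak and elm was the cheapest sufficient route. Computed without scatter, oak tops at 12.8%, and with partner alone changed at 12.5%. At the top of the flask starting material stands at 49.9%, and the ratio 0.239 turns that into 11.9%.

    starting material ⇌ open intermediate (K = 0.870, k = 0.380 h⁻¹)
    partner → second intermediate (k = 0.270 h⁻¹)
    open intermediate + second intermediate → target (k = 0.620 L mol⁻¹ h⁻¹)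
    2 second intermediate → homo product (k = 0.620 L mol⁻¹ h⁻¹)
    open intermediate → side product (k = 0.930 h⁻¹)
    starting material + protic impurity → quenched substrate (k = 0.470 L mol⁻¹ h⁻¹)
    starting material ⇌ dormant form (K = 1.00, k = 0.220 h⁻¹)

The same flask read at 6.0 h holds 8.22% of starting material, for which the ratio gives 1.96% of open intermediate. The computed amount is 2.35%.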